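At 0.667 min Thursday's flask held 2.6% of target, yet by 2.50 min it held 96.3%. I wanted the rule for when that sharp rise begins in a flask charged between the two earlier ones.

| flask | substrate | reagent | base | remark | time |
|---|---|---|---|---|---|
| Tuesday's | 1 mM | 1.5 equiv | 0.010 equiv | run made earlier |  |
| Thursday's | 1 mM | 1.5 equiv | 0.040 equiv | run made earlier |  |
| flask | 1.0 mM | 1.50 equiv | 0.0200 equiv |  | 15 min |

| Tuesday's: time / min | Tuesday's: target / % | Thursday's: time / min | Thursday's: target / % |
|---|---|---|---|
| 0.333 | 2.5 | 0.333 | 1.5 |
| 0.667 | 73.9 | 0.667 | 2.6 |
| 1.33 | 96.2 | 1.33 | 35.0 |
| 2.50 | 95.1 | 2.50 | 96.3 |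
| 4.00 | 89.4 | 4.00 | 92.1 |
| 8.00 | 78.2 | 8.00 | 79.9 |
| 15.0 | 62.8 | 15.0 | 64.0 |

(scatter of a reading: 1 percentage point)

* time up to 15 min at which target stands highest
* the amount of target, in percent of the substrate charged, at that time
* the first time at which target reaches 49%, in the same percent, in min



I read the two target columns against each other. Thursday's early readings lie below its 0.040 equiv of base, whereas Tuesday's first reading, 2.5%, already exceeds its 0.010 equiv. So I took a slow, steady reaction to run until it had made as much as the base charged, and the front to start then. Thursday's second row gives that slow rate as 0.0390 /min, as a fraction of the substrate charged.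

The quantity I carried is the base-clearing time, the base charged divided by the slow rate, which I took as a flask's induction period: 0.513 min for the new flask, against 0.257 min for Tuesday's and 1.03 min for Thursday's.

Tuesday's readings, joined by a straight line, reach the level asked at 0.551 min, which is 0.294 min after its clearing time. Adding that to Thursday's clearing time gives 1.32 min, but Thursday's reading at 1.33 min, 35.0%, still lay below the level asked, so the addition ran somewhat early for Thursday's flask. For the new flask the same addition gave me 0.807 min. Tuesday's highest reading, 96.2%, came 0.779 min after its crossing, so I put the peak near 1.59 min, at about that height.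

The forecast gave 0.83 min, 1.5 min and 96.7%, holding that “base must be used up before a fast, self-accelerating reaction takes over”.

The flask crossed at 0.838 min and peaked at 97.6% at 1.48 min.

    substrate + reagent + released group → target + 2 released group (k = 2.40 × 10⁵ /M²/s)
    substrate + reagent → target + released group (k = 0.430 /M/s)
    base + released group ⇌ salt, settled at all times (K = 1.30 × 10⁸ /M)
    target → over-reaction product (k = 5.40 × 10⁻⁴ /s)

The crossing came 0.0310 min after my reckoning from the base-clearing time. For the neighbouring flask, with reagent cut to 0.900 equiv, I took the slow rate in proportion to reagent, as the scheme's uncatalysed step has it. Its clearing time becomes 0.855 min, longer than the flask's. That neighbour's target peaked at 84.2%. Reagent was now the limiting reagent: at the end it stood at 0%, with 58.2% target and 10.0% substrate.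

The runs come from a simulation for substances that don't exist, and the scatter is random.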